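**Plan**

1. Retrosynthesis: both C–Br bonds (C9, C12) go back to a diol by double SN2 inversion. The (E)-enyne goes back to an allyl group on C6 (C3=C4 by cross-metathesis, C1 by alkyne homologation). The C9–C10 bond is then cut, which opens the tetrahydropyran (O-a, C6–C10) and the oxocane (O-b, C7–C13) together and leaves one eight-membered 1,4-dioxocine (O-a, C10, C11, C12, C13, O-b, C7, C6).
2. Feature that allows this: C10 bears O-a and stands 1,3 to C12, so C12–Br can come from a ketone and O-a–C10=C11–C12=O is a ring vinylogous ester with C10 as acceptor. C9 ends a two-carbon arm on C7 and is the sixth atom from C10 (C9–C8–C7–C6–O-a–C10), so a C9 ketyl from an aldehyde closes the six-membered ring onto C10.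
3. Forward order: chain assembly (C8 to the C7 epoxide carbon, O-b–C13 ether, C5–C6 allylation, C11–C12 alkynyl ketone); O-a–C10 oxa-Michael closure gives the dioxocine; the SmI2 ketyl–olefin cyclization then makes tetrahydropyran and oxocane at once; ketone reduction, enyne, dibromination.
4. Stereochemistry: C7 from (R)-trityl glycidyl ether; C13 from (S)-2-bromobutanoic acid by SN2 inversion; C6 by chelation-controlled allylation; C10 and C9 in the key step; C12 by hydride attack anti to ethyl; final C9 and C12 by inversion on bromination.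

Key step: step 10

Remark: carbons are numbered C1–C15 along the chain of the target (C1 = alkyne CH, C15 = ethyl CH3); O-a is the ring oxygen between C6 and C10, O-b the one between C7 and C13. In the bicycle names C1 = C7, O2 = O-b, C3 = C13, C4 = C12, C5 = C11, C6 = C10, O7 = O-a, C8 = C6, C9 = C8, C10 = C9. Compounds 1, 2 and 5 are taken to be commercial.

**Step 1**
Reactants: 1 1,3-dithiane; 2 (R)-trityl glycidyl ether
Product: 4 (2R)-1-(1,3-dithian-2-yl)-3-(triphenylmethoxy)propan-2-ol, via 2-lithio-1,3-dithiane 3 (not isolated)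
Conditions: n-BuLi (1.05 equiv), THF, −30 °C; then 2, −30 to 0 °C; H2O
Reagents that add atoms: n-butyllithium, [Li]CCCC (lithium of 3 only)
Why: Epoxide opening by a lithiated dithiane (Corey–Seebach umpolung) at the unsubstituted epoxide carbon should give the secondary alcohol without touching the stereocentre, so C7 is taken unchanged from 2 and the dithiane carries C9 as a masked aldehyde.

**Step 2**
Reactants: 4 (2R)-1-(1,3-dithian-2-yl)-3-(triphenylmethoxy)propan-2-ol; 5 (S)-2-bromobutanoic acid
Product: 6 (2R)-2-{[(2R)-1-(1,3-dithian-2-yl)-3-(triphenylmethoxy)propan-2-yl]oxy}butanoic acid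
Conditions: NaH (3 equiv), THF, 0 °C; then 5 (1.3 equiv), 0 to 55 °C; cold 1 M HCl to pH 3
Reagents that add atoms: none
Why: Williamson ether synthesis with the sodium salt of an α-bromo acid, a known way to O-alkylate hindered secondary alcohols with clean SN2 inversion, should turn the (S)-bromide into the (R)-configured C13 ether, the carboxylate charge protecting the α-hydrogen against enolization and elimination.

**Step 3**
Reactants: 6 (2R)-2-{[(2R)-1-(1,3-dithian-2-yl)-3-(triphenylmethoxy)propan-2-yl]oxy}butanoic acid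
Product: 8 (2R)-2-{[(2R)-1-(1,3-dithian-2-yl)-3-(triphenylmethoxy)propan-2-yl]oxy}-N-methoxy-N-methylbutanamide, via acyl imidazolide 7 (not isolated)
Conditions: CDI (1.2 equiv), CH2Cl2, rt; then MeNH(OMe)·HCl (1.5 equiv), rt
Reagents that add atoms: 1,1'-carbonyldiimidazole, O=C(n1ccnc1)n1ccnc1 (imidazolyl group of 7 only); N,O-dimethylhydroxylamine hydrochloride, CNOC.Cl
Why: Amide formation through the acyl imidazolide 7 should give the N-methoxy-N-methylamide without epimerization at C13, since an α-alkoxy acid has no azlactone pathway.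

**Step 4**
Reactants: 8 (2R)-2-{[(2R)-1-(1,3-dithian-2-yl)-3-(triphenylmethoxy)propan-2-yl]oxy}-N-methoxy-N-methylbutanamide
Product: 9 (2R)-2-{[(2R)-1-(1,3-dithian-2-yl)-3-hydroxypropan-2-yl]oxy}-N-methoxy-N-methylbutanamide
Conditions: TsOH·H2O (0.1 equiv), MeOH/CH2Cl2 (1:1), rt
Reagents that add atoms: none
Why: Acid-catalysed methanolysis of the trityl ether (SN1 through the trityl cation) should free the C6 hydroxyl while the dithiane, the amide and the ether stay intact.

**Step 5**
Reactants: 9 (2R)-2-{[(2R)-1-(1,3-dithian-2-yl)-3-hydroxypropan-2-yl]oxy}-N-methoxy-N-methylbutanamide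
Product: 10 (2R)-2-{[(2R)-1-(1,3-dithian-2-yl)-3-oxopropan-2-yl]oxy}-N-methoxy-N-methylbutanamide
Conditions: SO3·pyridine (3 equiv), DMSO, i-Pr2NEt (5 equiv), CH2Cl2, 0 °C; used crude
Reagents that add atoms: none
Why: Parikh–Doering oxidation should give the α-alkoxy aldehyde at 0 °C without oxidizing the dithiane sulfur or epimerizing C7.

**Step 6**
Reactants: 10 (2R)-2-{[(2R)-1-(1,3-dithian-2-yl)-3-oxopropan-2-yl]oxy}-N-methoxy-N-methylbutanamide
Product: 11 (2R)-2-{[(2R,3R)-1-(1,3-dithian-2-yl)-3-hydroxyhex-5-en-2-yl]oxy}-N-methoxy-N-methylbutanamide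
Conditions: MgBr2·OEt2 (2.5 equiv), CH2Cl2, −78 °C; then CH2=CHCH2SnBu3 (1.5 equiv), −78 to −20 °C
Reagents that add atoms: allyltributylstannane, C=CC[Sn](CCCC)(CCCC)CCCC
Why: Chelation-controlled allylstannane addition to an α-alkoxy aldehyde: MgBr2 bridges the aldehyde oxygen and the C7 ether oxygen, the allyl group attacks the face opposite the C8 arm, and the 6,7-syn alcohol with (6R) configuration should result, the amide being inert to the stannane.

**Step 7**
Reactants: 11 (2R)-2-{[(2R,3R)-1-(1,3-dithian-2-yl)-3-hydroxyhex-5-en-2-yl]oxy}-N-methoxy-N-methylbutanamide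
Product: 12 (4R)-4-{[(2R,3R)-1-(1,3-dithian-2-yl)-3-hydroxyhex-5-en-2-yl]oxy}hex-1-yn-3-one
Conditions: HC≡CMgBr (3.5 equiv), THF, −20 to 0 °C; aq NH4Cl
Reagents that add atoms: ethynylmagnesium bromide, C#C[Mg]Br
Why: Weinreb ketone synthesis: the N-methoxy-N-methylamide should stop at the ketone stage after one addition of the alkynyl Grignard reagent, the first equivalent being spent on the free hydroxyl, and C13 is not enolized under these conditions.

**Step 8**
Reactants: 12 (4R)-4-{[(2R,3R)-1-(1,3-dithian-2-yl)-3-hydroxyhex-5-en-2-yl]oxy}hex-1-yn-3-one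
Product: 13 (2R,3R,5Z,8R)-2-(1,3-dithian-2-ylmethyl)-8-ethyl-3-(prop-2-en-1-yl)-2,3-dihydro-1,4-dioxocin-7(8H)-one
Conditions: DABCO (0.2 equiv), CH2Cl2 (0.005 M), rt
Reagents that add atoms: none
Why: Amine-catalysed oxa-Michael addition of the C6 hydroxyl to the ynone, the intramolecular form of a standard synthesis of β-alkoxy enones, should close the eight-membered ring, which can only hold the (Z)-enone; the cis double bond and the two ring oxygens lower transannular strain and high dilution suppresses oligomers.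

**Step 9**
Reactants: 13 (2R,3R,5Z,8R)-2-(1,3-dithian-2-ylmethyl)-8-ethyl-3-(prop-2-en-1-yl)-2,3-dihydro-1,4-dioxocin-7(8H)-one
Product: 14 2-[(2R,3R,5Z,8R)-8-ethyl-7-oxo-3-(prop-2-en-1-yl)-2,3,7,8-tetrahydro-1,4-dioxocin-2-yl]acetaldehyde
Conditions: PhI(OCOCF3)2 (1.5 equiv), MeCN/H2O (9:1), 0 °C, 10 min
Reagents that add atoms: water, O
Why: Oxidative dithiane hydrolysis with a trivalent iodine reagent should free the C9 aldehyde within minutes at 0 °C, sparing the terminal alkene and the electron-poor vinylogous ester; the aldehyde is unmasked only after the C6 oxygen is tied up in the ring, so no lactol can form.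

**Step 10**
Reactants: 14 2-[(2R,3R,5Z,8R)-8-ethyl-7-oxo-3-(prop-2-en-1-yl)-2,3,7,8-tetrahydro-1,4-dioxocin-2-yl]acetaldehyde
Product: 17 (1R,3R,6S,8R,10R)-3-ethyl-10-hydroxy-8-(prop-2-en-1-yl)-2,7-dioxabicyclo[4.2.2]decan-4-one, via samarium ketyl radical 15 (not isolated), via samarium enolate 16 (not isolated)
Conditions: SmI2 (2.3 equiv, 0.1 M in THF), MeOH (3 equiv), THF, −78 to 0 °C
Reagents that add atoms: samarium diiodide, I[Sm]I (samarium and iodine of 15 and 16 only)
Why: SmI2 reduces the aldehyde to the samarium ketyl radical 15, whose nucleophilic carbon C9 adds to C10, the β-carbon of the ring vinylogous ester, and a second SmI2 reduces the resulting α-keto radical to the samarium enolate 16, which methanol protonates at C11. The closest known reaction type is the SmI2-mediated reductive cyclization of an aldehyde onto a β-alkoxy acrylate or β-alkoxy enone, the standard entry to 2-alkyl-3-hydroxytetrahydropyrans. The tetrahydropyran (O-a, C6, C7, C8, C9, C10) closes in the 6-exo-trig mode, and because the acceptor double bond already lies in the eight-membered ring the same bond closes the oxocane (O-b, C7 to C13) as a bridging closure across that ring, so no separate medium-ring cyclization is needed. C10 is set by the tether, since C9 can reach only the face of C10=C11 that carries the C7 arm, which puts C10–H cis to C6–H and C7–H; C9 is set by placement of the bulky samarium-bound oxygen on the open side, anti to C11 and away from the four-atom bridge, which is the 2,3-trans outcome of the acyclic reaction class. The step needs the aldehyde to be reduced before the vinylogous ester and before the α-alkoxy ketone of the product: the aldehyde is the best electron acceptor present, SmI2 is limited to little more than two equivalents without polar additive, and the isolated allyl group is not an acceptor for the ketyl.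

**Step 11**
Reactants: 17 (1R,3R,6S,8R,10R)-3-ethyl-10-hydroxy-8-(prop-2-en-1-yl)-2,7-dioxabicyclo[4.2.2]decan-4-one
Product: 18 (1R,3R,4R,6S,8R,10R)-3-ethyl-8-(prop-2-en-1-yl)-2,7-dioxabicyclo[4.2.2]decane-4,10-diol
Conditions: LiBH(s-Bu)3 (2.5 equiv), THF, −78 °C; H2O
Reagents that add atoms: none
Why: Substrate-controlled ketone reduction with a bulky hydride: attack on C12 from the face turned toward the C8–C9 bridge, anti to the C13 ethyl group and to the C6 side chain, should give the alcohol cis to ethyl (12R), the configuration that later inverts to the bromide.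

**Step 12**
Reactants: 18 (1R,3R,4R,6S,8R,10R)-3-ethyl-8-(prop-2-en-1-yl)-2,7-dioxabicyclo[4.2.2]decane-4,10-diol
Product: 19 (2E)-4-[(1R,3R,4R,6S,8R,10R)-3-ethyl-4,10-dihydroxy-2,7-dioxabicyclo[4.2.2]decan-8-yl]but-2-enal
Conditions: (E)-crotonaldehyde (10 equiv), second-generation Hoveyda–Grubbs catalyst (5 mol%), CH2Cl2, 40 °C
Reagents that add atoms: (E)-crotonaldehyde, C/C=C/C=O
Why: Olefin cross-metathesis of a terminal alkene with an electron-poor partner should give the (E)-enal selectively, and the free hydroxyls are tolerated by the ruthenium carbene.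

**Step 13**
Reactants: 19 (2E)-4-[(1R,3R,4R,6S,8R,10R)-3-ethyl-4,10-dihydroxy-2,7-dioxabicyclo[4.2.2]decan-8-yl]but-2-enal
Product: 20 (1R,3R,4R,6S,8R,10R)-3-ethyl-8-[(2E)-pent-2-en-4-yn-1-yl]-2,7-dioxabicyclo[4.2.2]decane-4,10-diol
Conditions: Me3SiCHN2 (4 equiv), LiN(i-Pr)2 (4 equiv), THF, −78 °C; then 19, −78 to 0 °C; H2O
Reagents that add atoms: (trimethylsilyl)diazomethane, C[Si](C)(C)C=[N+]=[N-]
Why: Colvin rearrangement: lithiated trimethylsilyldiazomethane should convert the enal into the terminal alkyne with one added carbon and without touching the (E)-alkene, two equivalents of the base being held by the hydroxyls as alkoxides.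

**Step 14**
Reactants: 20 (1R,3R,4R,6S,8R,10R)-3-ethyl-8-[(2E)-pent-2-en-4-yn-1-yl]-2,7-dioxabicyclo[4.2.2]decane-4,10-diol
Product: 21 (1R,3R,4S,6S,8R,10S)-4,10-dibromo-3-ethyl-8-[(2E)-pent-2-en-4-yn-1-yl]-2,7-dioxabicyclo[4.2.2]decane
Conditions: CBr4 (6 equiv), P(n-C8H17)3 (12 equiv), toluene, 70 °C
Reagents that add atoms: carbon tetrabromide, BrC(Br)(Br)Br
Why: Appel-type bromination: both secondary hydroxyls are activated by the phosphine/CBr4 pair and displaced by bromide with SN2 inversion, bromide entering at C9 and at C12 from the unhindered side that faces the neighbouring bridge, which should set (9S) and (12S).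

**Compound list**

1 | 1,3-dithiane | C1CSCSC1 | starting material
2 | (R)-trityl glycidyl ether, (2R)-2-[(triphenylmethoxy)methyl]oxirane | O1C[C@@H]1COC(c1ccccc1)(c1ccccc1)c1ccccc1 | starting material
3 | 2-lithio-1,3-dithiane (not isolated) | [Li]C1SCCCS1 | intermediate
4 | (2R)-1-(1,3-dithian-2-yl)-3-(triphenylmethoxy)propan-2-ol | C1CSC(SC1)C[C@@H](O)COC(c1ccccc1)(c1ccccc1)c1ccccc1 | intermediate
5 | (S)-2-bromobutanoic acid | CC[C@H](Br)C(=O)O | starting material
6 | (2R)-2-{[(2R)-1-(1,3-dithian-2-yl)-3-(triphenylmethoxy)propan-2-yl]oxy}butanoic acid | CC[C@@H](O[C@H](CC1SCCCS1)COC(c1ccccc1)(c1ccccc1)c1ccccc1)C(=O)O | intermediate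
7 | acyl imidazolide of 6 (not isolated) | CC[C@@H](O[C@H](CC1SCCCS1)COC(c1ccccc1)(c1ccccc1)c1ccccc1)C(=O)n1ccnc1 | intermediate
8 | (2R)-2-{[(2R)-1-(1,3-dithian-2-yl)-3-(triphenylmethoxy)propan-2-yl]oxy}-N-methoxy-N-methylbutanamide | CC[C@@H](O[C@H](CC1SCCCS1)COC(c1ccccc1)(c1ccccc1)c1ccccc1)C(=O)N(C)OC | intermediate
9 | (2R)-2-{[(2R)-1-(1,3-dithian-2-yl)-3-hydroxypropan-2-yl]oxy}-N-methoxy-N-methylbutanamide | CC[C@@H](O[C@H](CC1SCCCS1)CO)C(=O)N(C)OC | intermediate
10 | (2R)-2-{[(2R)-1-(1,3-dithian-2-yl)-3-oxopropan-2-yl]oxy}-N-methoxy-N-methylbutanamide | CC[C@@H](O[C@H](CC1SCCCS1)C=O)C(=O)N(C)OC | intermediate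
11 | (2R)-2-{[(2R,3R)-1-(1,3-dithian-2-yl)-3-hydroxyhex-5-en-2-yl]oxy}-N-methoxy-N-methylbutanamide | CC[C@@H](O[C@H](CC1SCCCS1)[C@H](O)CC=C)C(=O)N(C)OC | intermediate
12 | (4R)-4-{[(2R,3R)-1-(1,3-dithian-2-yl)-3-hydroxyhex-5-en-2-yl]oxy}hex-1-yn-3-one | CC[C@@H](O[C@H](CC1SCCCS1)[C@H](O)CC=C)C(=O)C#C | intermediate
13 | (2R,3R,5Z,8R)-2-(1,3-dithian-2-ylmethyl)-8-ethyl-3-(prop-2-en-1-yl)-2,3-dihydro-1,4-dioxocin-7(8H)-one (O1 = O-b, C2 = C7, C3 = C6, O4 = O-a, C5 = C10, C7 = C12, C8 = C13) | C=CC[C@H]1O/C=C\C(=O)[C@@H](CC)O[C@@H]1CC1SCCCS1 | intermediate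
14 | 2-[(2R,3R,5Z,8R)-8-ethyl-7-oxo-3-(prop-2-en-1-yl)-2,3,7,8-tetrahydro-1,4-dioxocin-2-yl]acetaldehyde | C=CC[C@H]1O/C=C\C(=O)[C@@H](CC)O[C@@H]1CC=O | intermediate
15 | samarium ketyl radical of 14, C9-centred (not isolated) | C=CC[C@H]1O/C=C\C(=O)[C@@H](CC)O[C@@H]1C[CH]O[Sm](I)I | intermediate
16 | bicyclic samarium enolate (C11=C12) with samarium alkoxide at C9 (not isolated) | C=CC[C@H]1O[C@H]2C=C(O[Sm](I)I)[C@@H](CC)O[C@@H]1C[C@H]2O[Sm](I)I | intermediate
17 | (1R,3R,6S,8R,10R)-3-ethyl-10-hydroxy-8-(prop-2-en-1-yl)-2,7-dioxabicyclo[4.2.2]decan-4-one | C=CC[C@H]1O[C@H]2CC(=O)[C@@H](CC)O[C@@H]1C[C@H]2O | intermediate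
18 | (1R,3R,4R,6S,8R,10R)-3-ethyl-8-(prop-2-en-1-yl)-2,7-dioxabicyclo[4.2.2]decane-4,10-diol | C=CC[C@H]1O[C@H]2C[C@@H](O)[C@@H](CC)O[C@@H]1C[C@H]2O | intermediate
19 | (2E)-4-[(1R,3R,4R,6S,8R,10R)-3-ethyl-4,10-dihydroxy-2,7-dioxabicyclo[4.2.2]decan-8-yl]but-2-enal | O=C/C=C/C[C@H]1O[C@H]2C[C@@H](O)[C@@H](CC)O[C@@H]1C[C@H]2O | intermediate
20 | (1R,3R,4R,6S,8R,10R)-3-ethyl-8-[(2E)-pent-2-en-4-yn-1-yl]-2,7-dioxabicyclo[4.2.2]decane-4,10-diol | C#C/C=C/C[C@H]1O[C@H]2C[C@@H](O)[C@@H](CC)O[C@@H]1C[C@H]2O | intermediate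
21 | (1R,3R,4S,6S,8R,10S)-4,10-dibromo-3-ethyl-8-[(2E)-pent-2-en-4-yn-1-yl]-2,7-dioxabicyclo[4.2.2]decane | C#C/C=C/C[C@H]1O[C@H]2C[C@H](Br)[C@@H](CC)O[C@@H]1C[C@@H]2Br | target

**Totals**

Total step count: 14. Longest linear sequence: 14 steps (from 2 to 21).

**Steps most likely to fail**

Step 10. The control of the ketyl orientation in the boat-like bridging transition state may be poor: the samarium-bound oxygen may settle anti to O-a, which would give the C9 epimer, and part of the aldehyde may simply be reduced. In the fallback, C9 is set by reagent control and not by the cyclization. It sets out from 14: the same cyclization would then deliver the C9-epimeric hydroxy ketone F1. A Mitsunobu reaction (4-nitrobenzoic acid, PPh3, diisopropyl azodicarboxylate, toluene, 0 °C to rt) would invert C9 and give the 4-nitrobenzoate F2. LiBH(s-Bu)3 at −78 °C would reduce the C12 ketone as in step 11 to the hydroxy ester F3. K2CO3 in MeOH at 0 °C would cleave the ester, and the route is rejoined at diol 18.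

Step 8. Intermolecular conjugate addition may win over ring closure, so that acyclic (E)-configured oligomers form in place of the strained (Z)-ring. The fallback closes the ring under thermodynamic control by exchange at a trigonal carbon, not by kinetic addition to the alkyne. It sets out from 12: MeOH with N-methylmorpholine (cat.) would give the (E)-β-methoxy enone F4. PPTS (cat.) in toluene at 80 °C with 5 Å molecular sieves at high dilution would then exchange methanol for the C6 hydroxyl by reversible addition–elimination at C10, and the route is rejoined at 13.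

Step 14. Under the hot phosphine conditions E2 elimination or participation of a neighbouring ring oxygen may compete, and substitution at the more hindered C9 may be slow, with loss of configuration. The fallback separates activation from substitution. It sets out from 20: ClCH2SO2Cl and 2,6-lutidine in CH2Cl2 at 0 °C would give the bis(chloromethanesulfonate) F5. n-Bu4NBr in toluene at 60 °C would displace both sulfonates with inversion, and the route is rejoined at 21.

**Further compounds**

F1 | step 10 | (1R,3R,6S,8R,10S)-3-ethyl-10-hydroxy-8-(prop-2-en-1-yl)-2,7-dioxabicyclo[4.2.2]decan-4-one | C=CC[C@H]1O[C@H]2CC(=O)[C@@H](CC)O[C@@H]1C[C@@H]2O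
F2 | step 10 | (1R,3R,6S,8R,10R)-3-ethyl-4-oxo-8-(prop-2-en-1-yl)-2,7-dioxabicyclo[4.2.2]decan-10-yl 4-nitrobenzoate | C=CC[C@H]1O[C@H]2CC(=O)[C@@H](CC)O[C@@H]1C[C@H]2OC(=O)c1ccc(cc1)[N+](=O)[O-]
F3 | step 10 | (1R,3R,4R,6S,8R,10R)-3-ethyl-4-hydroxy-8-(prop-2-en-1-yl)-2,7-dioxabicyclo[4.2.2]decan-10-yl 4-nitrobenzoate | C=CC[C@H]1O[C@H]2C[C@@H](O)[C@@H](CC)O[C@@H]1C[C@H]2OC(=O)c1ccc(cc1)[N+](=O)[O-]
F4 | step 8 | (1E,4R)-4-{[(2R,3R)-1-(1,3-dithian-2-yl)-3-hydroxyhex-5-en-2-yl]oxy}-1-methoxyhex-1-en-3-one | CC[C@@H](O[C@H](CC1SCCCS1)[C@H](O)CC=C)C(=O)/C=C/OC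
F5 | step 14 | (1R,3R,4R,6S,8R,10R)-3-ethyl-8-[(2E)-pent-2-en-4-yn-1-yl]-2,7-dioxabicyclo[4.2.2]decane-4,10-diyl bis(chloromethanesulfonate) | C#C/C=C/C[C@H]1O[C@H]2C[C@@H](OS(=O)(=O)CCl)[C@@H](CC)O[C@@H]1C[C@H]2OS(=O)(=O)CCl
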